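**Retrosynthetic overview**
1. The (E,E,E)-triene is built last by Julia–Kocienski disconnection to aldehyde **16** and dienyl PT-sulfone **21**. **16** comes from ozonolysis of the terminal alkene in **15**.
2. The only ring in the target, the 1,2-dioxolane, is closed in one light-driven Markovnikov cycloperoxidation of hydroperoxy-alkene **14** (Step 10). This sets C5 cis to C3.
3. C3 comes from (S)-lactic acid through Seebach's self-regeneration of stereocentres, then the epoxide **7** and β-lactone **13**. The chain is attached by Cu-catalysed opening of **7** with a vinyl Grignard. The β-lactone is opened by H2O2 with inversion to give the tertiary hydroperoxide.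
4. The dioxolanone, epoxide and β-lactone rings are all transient and are opened again; the dioxolane is formed once.

Assumption: the target is the cis-(3R,5R) dioxolane acid with the (9E,11E,13E)-triene exactly as in the SMILES. All numbered starting materials are purchasable.

---

**Step 1**
Reactants: **1** (S)-lactic acid; **2** pivaldehyde
Product: **3** (2S,5S)-2-tert-butyl-5-methyl-1,3-dioxolan-4-one
Conditions: p-TsOH (cat.), pentane, reflux, Dean–Stark; recrystallise the cis isomer
Reagents that add atoms: none
Why: Acid-catalysed acetalisation gives the cis-dioxolanone. Its tBu group is the stereochemical relay that lets the lactate stereocentre survive enolisation (Seebach self-regeneration of stereocentres).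

**Step 2**
Reactants: **3**; **4** tert-butyl bromoacetate
Product: **5** tert-butyl 2-[(2S,5R)-2-tert-butyl-5-methyl-4-oxo-1,3-dioxolan-5-yl]acetate
Conditions: LDA, THF, −78 °C; then **4**, −78 → −30 °C
Reagents that add atoms: none
Why: The enolate is alkylated anti to tBu, so CH2CO2tBu takes the place of the removed H with retention of the lactate geometry. This creates the quaternary centre that becomes C3 (SRS alkylation).

**Step 3**
Reactant: **5**
Product: **6** tert-butyl (3R)-3,4-dihydroxy-3-methylbutanoate (neopentyl alcohol is a by-product)
Conditions: LiBH4, THF, 0 °C → rt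
Reagents that add atoms: none
Why: The acylal carbonyl is far more electrophilic than the tBu ester. Hydride reduction frees the primary and tertiary OH groups without breaking any bond at the stereocentre (chemoselective lactone reduction).

**Step 4**
Reactant: **6**
Product: **7** tert-butyl 2-[(2R)-2-methyloxiran-2-yl]acetate
Conditions: TsCl, Et3N, DMAP, CH2Cl2, 0 °C; then NaH, THF, 0 °C
Reagents that add atoms: none
Why: TsCl reacts selectively at the primary OH. The tertiary alkoxide then closes the epoxide by 3-exo-tet displacement at CH2, so the C3–O bond and its configuration are retained (intramolecular Williamson).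

**Step 5**
Reactants: **8** 2,3-dibromopropene; **9** 9-bromonon-1-ene
Product: **10** 2-bromododeca-1,11-diene
Conditions: **9**, Mg, THF, rt to make the Grignard; then add to **8**, Li2CuCl4 (3 mol%), THF, −20 °C
Reagents that add atoms: none
Why: Cu-catalysed SN2 displacement of the allylic bromide leaves the vinylic C–Br intact (Kochi-type Grignard coupling). This fragment carries C5 and the eight CH2 plus the terminal alkene that later becomes the aldehyde.

**Step 6**
Reactants: **7**; **10**
Product: **11** tert-butyl (3S)-3-hydroxy-3-methyl-5-methylidenepentadec-14-enoate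
Conditions: **10**, Mg, THF, 40 °C; then CuI (10 mol%), **7**, THF, −30 °C
Reagents that add atoms: none
Why: The vinyl cuprate opens the epoxide at the unhindered CH2 (forming C4–C5). The tertiary C3–O bond is not touched, so the pool-derived configuration is kept (Cu-catalysed Grignard epoxide opening).

**Step 7**
Reactant: **11**
Product: **12** (3S)-3-hydroxy-3-methyl-5-methylidenepentadec-14-enoic acid
Conditions: ZnBr2 (5 equiv), CH2Cl2, rt
Reagents that add atoms: none
Why: Mild Lewis-acid cleavage of the tBu ester (isobutene loss) leaves the tertiary alcohol and both alkenes untouched.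

**Step 8**
Reactant: **12**
Product: **13** (4S)-4-methyl-4-(2-methylidenedodec-11-en-1-yl)oxetan-2-one
Conditions: PhSO2Cl, pyridine, 0 °C
Reagents that add atoms: none
Why: Adam β-lactonisation. The acid becomes a mixed sulfonic anhydride and the tertiary OH closes the four-membered ring by acyl substitution, so no bond to the stereocentre is broken.

**Step 9**
Reactants: **13**; hydrogen peroxide (reagent)
Product: **14** (3R)-3-hydroperoxy-3-methyl-5-methylidenepentadec-14-enoic acid
Conditions: H2O2 (50% aq., 10 equiv), Sc(OTf)3 (5 mol%), MeCN, 0 °C
Reagents that add atoms: hydrogen peroxide, OO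
Why: Proposed new method: alkyl–oxygen cleavage of the 4,4-disubstituted β-lactone by H2O2 proceeds SN2-like, with the tethered carboxylate leaving inside a tight ion pair. That carboxylate shields the original face, so HOO⁻ enters anti, inverting C3 from (S) to (R). The closest known reaction types are SN2 opening of β-lactones at C4 with inversion and acid-catalysed perhydrolysis of tertiary epoxides.

**Step 10**
Reactant: **14**
Product: **15** 2-[(3R,5R)-5-(dec-9-en-1-yl)-3,5-dimethyl-1,2-dioxolan-3-yl]acetic acid
Conditions: Co(salen)Cl (5 mol%), [Ir{dF(CF3)ppy}2(dtbbpy)]PF6 (1 mol%), PhSiH3 (1.5 equiv), N-fluoro-2,4,6-trimethylpyridinium triflate (1.5 equiv), MeCN/PhCF3, blue LEDs (450 nm), 25 °C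
Reagents that add atoms: none (only H from the silane; the product is an isomer of **14**)
Why: Proposed new method: light-driven Co–H metal-hydride H-atom transfer gives H• to the CH2 of the 1,1-disubstituted alkene (faster than to the remote monosubstituted alkene). The tertiary radical is captured by Co(II) and photo-oxidised to a Co(IV)-alkyl, which is displaced intramolecularly by the hydroperoxide OH. This closes the five-membered peroxide ring at C5 (Markovnikov, not the 6-endo radical mode) and forms the key C5–O bond. The nearest known reaction is Co-salen radical-polar-crossover hydroalkoxylation, here with a hydroperoxide as the internal nucleophile. C3 is untouched. C5 is set by an envelope transition state with both larger groups (CH2CO2H and the chain) pseudo-equatorial, giving the cis-(3R,5R) isomer.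

**Step 11**
Reactant: **15**
Product: **16** 2-[(3R,5R)-3,5-dimethyl-5-(9-oxononyl)-1,2-dioxolan-3-yl]acetic acid
Conditions: O3, CH2Cl2, −78 °C; then Me2S, −78 °C → rt
Reagents that add atoms: ozone, O=[O+][O-]
Why: Only the terminal alkene remains, so ozonolysis gives the aldehyde (C14). Ozone and Me2S leave the dialkyl peroxide and the acid intact.

**Step 12**
Reactant: **17** (2E,4E)-hepta-2,4-dienal
Product: **18** (2E,4E)-hepta-2,4-dien-1-ol
Conditions: NaBH4, CeCl3·7H2O, MeOH, 0 °C
Reagents that add atoms: none
Why: Luche 1,2-reduction keeps the diene geometry.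

**Step 13**
Reactants: **18**; **19** 1-phenyl-1H-tetrazole-5-thiol
Product: **20** 5-[(2E,4E)-hepta-2,4-dien-1-ylsulfanyl]-1-phenyl-1H-tetrazole
Conditions: PPh3, DIAD, THF, 0 °C
Reagents that add atoms: none
Why: Mitsunobu thioetherification at the primary allylic alcohol; the diene is untouched.

**Step 14**
Reactant: **20**
Product: **21** 5-[(2E,4E)-hepta-2,4-dien-1-ylsulfonyl]-1-phenyl-1H-tetrazole
Conditions: H2O2 (30% aq.), (NH4)6Mo7O24·4H2O (cat.), EtOH, 0 °C → rt
Reagents that add atoms: hydrogen peroxide, OO
Why: Molybdate-catalysed oxidation of the sulfide to the PT-sulfone needed for the olefination.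

**Step 15**
Reactants: **16**; **21**
Product: **22** target, 2-[(3R,5R)-3,5-dimethyl-5-[(9E,11E,13E)-hexadeca-9,11,13-trien-1-yl]-1,2-dioxolan-3-yl]acetic acid
Conditions: **21**, KHMDS (3.3 equiv), THF, −78 °C; add **16**; warm to rt
Reagents that add atoms: none
Why: Julia–Kocienski olefination forms the new E-alkene and carries over the (E,E)-diene. The first equivalent of base deprotonates the acid. The peroxide tolerates KHMDS because both peroxide-bearing carbons are quaternary and have no α-H.

---

**Compound list**

1 | (S)-lactic acid | C[C@H](O)C(=O)O | starting material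
2 | pivaldehyde | CC(C)(C)C=O | starting material
3 | (2S,5S)-2-tert-butyl-5-methyl-1,3-dioxolan-4-one | C[C@@H]1O[C@H](C(C)(C)C)OC1=O | intermediate
4 | tert-butyl bromoacetate | CC(C)(C)OC(=O)CBr | starting material
5 | tert-butyl 2-[(2S,5R)-2-tert-butyl-5-methyl-4-oxo-1,3-dioxolan-5-yl]acetate | CC(C)(C)OC(=O)C[C@@]1(C)O[C@H](C(C)(C)C)OC1=O | intermediate
6 | tert-butyl (3R)-3,4-dihydroxy-3-methylbutanoate | CC(C)(C)OC(=O)C[C@@](C)(O)CO | intermediate
7 | tert-butyl 2-[(2R)-2-methyloxiran-2-yl]acetate | CC(C)(C)OC(=O)C[C@]1(C)CO1 | intermediate
8 | 2,3-dibromopropene | C=C(Br)CBr | starting material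
9 | 9-bromonon-1-ene | C=CCCCCCCCBr | starting material
10 | 2-bromododeca-1,11-diene | C=C(Br)CCCCCCCCC=C | intermediate
11 | tert-butyl (3S)-3-hydroxy-3-methyl-5-methylidenepentadec-14-enoate | CC(C)(C)OC(=O)C[C@@](C)(O)CC(=C)CCCCCCCCC=C | intermediate
12 | (3S)-3-hydroxy-3-methyl-5-methylidenepentadec-14-enoic acid | OC(=O)C[C@@](C)(O)CC(=C)CCCCCCCCC=C | intermediate
13 | (4S)-4-methyl-4-(2-methylidenedodec-11-en-1-yl)oxetan-2-one | O=C1C[C@](C)(CC(=C)CCCCCCCCC=C)O1 | intermediate
14 | (3R)-3-hydroperoxy-3-methyl-5-methylidenepentadec-14-enoic acid | OC(=O)C[C@](C)(OO)CC(=C)CCCCCCCCC=C | intermediate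
15 | 2-[(3R,5R)-5-(dec-9-en-1-yl)-3,5-dimethyl-1,2-dioxolan-3-yl]acetic acid | C=CCCCCCCCC[C@]1(C)C[C@](C)(CC(=O)O)OO1 | intermediate
16 | 2-[(3R,5R)-3,5-dimethyl-5-(9-oxononyl)-1,2-dioxolan-3-yl]acetic acid | O=CCCCCCCCC[C@]1(C)C[C@](C)(CC(=O)O)OO1 | intermediate
17 | (2E,4E)-hepta-2,4-dienal | CC/C=C/C=C/C=O | starting material
18 | (2E,4E)-hepta-2,4-dien-1-ol | CC/C=C/C=C/CO | intermediate
19 | 1-phenyl-1H-tetrazole-5-thiol | Sc1nnnn1-c1ccccc1 | starting material
20 | 5-[(2E,4E)-hepta-2,4-dien-1-ylsulfanyl]-1-phenyl-1H-tetrazole | CC/C=C/C=C/CSc1nnnn1-c1ccccc1 | intermediate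
21 | 5-[(2E,4E)-hepta-2,4-dien-1-ylsulfonyl]-1-phenyl-1H-tetrazole | CC/C=C/C=C/CS(=O)(=O)c1nnnn1-c1ccccc1 | intermediate
22 | 2-[(3R,5R)-3,5-dimethyl-5-[(9E,11E,13E)-hexadeca-9,11,13-trien-1-yl]-1,2-dioxolan-3-yl]acetic acid | CC/C=C/C=C/C=C/CCCCCCCC[C@]1(C)C[C@](C)(CC(=O)O)OO1 | target

---

**Total step count:** 15 (longest linear sequence: 11 steps, from **1** through Steps 1–4, 6–11 and 15).

**Three steps most likely to fail**

1. **Step 10 (proposed new light-driven cycloperoxidation).** The free hydroperoxide can be reduced by Co(II) or silane, the remote terminal alkene can compete, and the cis/trans ratio at C5 is uncertain.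
   Fallback: drop the Co/photoredox system and use known Brønsted-acid-catalysed Markovnikov cyclisation of the hydroperoxy-alkene (cat. TfOH, HFIP, 0 °C), an ionic hydroalkoxylation analogue. Any cis/trans mixture would be equilibrated through the peroxycarbenium ion.
2. **Step 9 (proposed new β-lactone perhydrolysis).** HOO⁻ may attack the acyl carbon to give the peracid instead, or the tertiary centre may ionise and partly racemise.
   Fallback: use known perhydrolysis of epoxide **7** (H2O2, cat. H2SO4, inversion at the tertiary carbon) to give the hydroperoxy alcohol. Then protect the OOH, oxidise the CH2OH to the aldehyde, and olefinate with the C5 ylide to give an allylic tertiary hydroperoxide. This closes by the same Markovnikov cyclisation as Step 10.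
3. **Step 15 (Julia–Kocienski).** E,E,E selectivity with a dienyl PT-sulfone may be partial, and the acid uses up extra base.
   Fallback: Takai CrCl2/CHI3 olefination of **16** to the (E)-vinyl iodide, then Suzuki coupling with (1E,3E)-hexa-1,3-dienyl pinacol boronate. This preserves all three alkene geometries.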